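**Retrosynthetic overview**

1. Numbering used throughout: C1 = CH–O(angelate), C2 = CH2, C3 = CH–O(senecioate), C4 = CMe2, C5 = cyclobutane CH on C4, C6 = cyclobutane CH on the ketone, C7 = C=O, C8 = enone CH, C9 = enone C(Me), C10 = cyclobutane CH on C9, C11 = cyclobutane C(Me) on C1. The target comes from the enone diol by two acylations, angelate last.
2. The cyclohexenone ring C5–C6–C7–C8–C9–C10 comes from the five-membered ketone ring C5–C6–C7–C9–C10 of a bicyclo[2.1.1]hexan-2-one: C8 is inserted between C7 and C9 by dibromocarbene addition to the silyl enol ether and opening of the cyclopropane. Enabling feature: C6 is a cyclobutane bridgehead, so the C7 ketone can enolise only toward C9; the tetrasubstituted C7=C9 enol ether (Me on C9) fixes the insertion site and the enone methyl, and the strain of the bicyclo[2.1.1]hexane drives the opening.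
3. The seven-membered ring comes from a reductive aldol of C4 onto the C5 cyclobutanone across the cyclobutane, followed by radical removal of the bridgehead C5–OH.
4. The cyclobutane C5–C6–C11–C10 and the five-membered ring are formed together by an intramolecular keteniminium–alkene [2+2] of an acyclic (E)-alkenyl amide (bonds C5–C10 and C6–C11); alkene geometry sets C11, the C9 methyl sets the absolute sense of the cage.
5. The chain comes from anti-crotylation, cross-metathesis and a boron aldol. Ring order: cyclobutane plus five-membered ring (step 6), seven-membered ring (step 7), six-membered enone ring by expansion (step 15).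

Key step: step 15

Assumption: the ligand antipode in step 1 and the borane antipode in step 4 are those expected from the published induction models; if the substrate reverses the sense, the other antipode is used.

**Route**

Step 1
Reactants: 1 3-hydroxy-N,N-dimethylpropanamide; 2 but-3-en-2-yl acetate
Product: 4 (3R,4S)-3-hydroxy-N,N,4-trimethylhex-5-enamide, via aldehyde 3 (not isolated)
Conditions: [Ir(cod)Cl]2 (2.5 mol %), (S)-SEGPHOS, 4-cyano-3-nitrobenzoic acid, Cs2CO3 (20 mol %), THF, 90 °C
Reagents that add atoms: none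
Why: Iridium-catalysed transfer-hydrogenative carbonyl crotylation: the alcohol is dehydrogenated to aldehyde 3, which is trapped by the (E)-σ-crotyliridium species through a closed chair transition state, so the anti relation C7–OH/C9–Me comes from the chair and the (3R,4S) configuration from the ligand.

Step 2
Reactants: 4 (3R,4S)-3-hydroxy-N,N,4-trimethylhex-5-enamide
Product: 5 (3R,4S)-N,N,4-trimethyl-3-(triethylsilyloxy)hex-5-enamide
Conditions: Et3SiCl, imidazole, DMF, 0 → 25 °C
Reagents that add atoms: chlorotriethylsilane, CC[Si](Cl)(CC)CC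
Why: Standard silylation of a secondary alcohol; the triethylsilyl ether is chosen because it can later be removed beside a hindered TBS ether and a PMB ether.

Step 3
Reactants: 5 (3R,4S)-N,N,4-trimethyl-3-(triethylsilyloxy)hex-5-enamide; 6 methacrolein
Product: 7 (3R,4S,5E)-N,N,4,6-tetramethyl-7-oxo-3-(triethylsilyloxy)hept-5-enamide
Conditions: second-generation Hoveyda–Grubbs catalyst (5 mol %), 6 (5 equiv), CH2Cl2, 40 °C
Reagents that add atoms: none
Why: Olefin cross-metathesis of a terminal alkene with methacrolein should give the conjugated trisubstituted enal as the thermodynamically preferred E isomer (C9 trans to CHO), the geometry that later fixes C11.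

Step 4
Reactants: 7 (3R,4S,5E)-N,N,4,6-tetramethyl-7-oxo-3-(triethylsilyloxy)hept-5-enamide; 8 3-methylbut-3-en-2-one
Product: 10 (3R,4S,5E,7R)-7-hydroxy-N,N,4,6,10-pentamethyl-9-oxo-3-(triethylsilyloxy)undeca-5,10-dienamide, via enol borinate 9 (not isolated)
Conditions: 8, (−)-Ipc2BCl, Et3N, Et2O, −78 → 0 °C; then 7, −78 → −20 °C; H2O2, pH 7 buffer, MeOH, 0 °C
Reagents that add atoms: none
Why: Boron aldol of a methyl ketone enol diisopinocampheylborinate (only the methyl of 8 can enolise) with 1,2-addition to the enal through a cyclic transition state, the isopinocampheyl groups selecting the aldehyde face that gives the R carbinol at C1 (reagent control, since the existing centres are remote).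

Step 5
Reactants: 10 (3R,4S,5E,7R)-7-hydroxy-N,N,4,6,10-pentamethyl-9-oxo-3-(triethylsilyloxy)undeca-5,10-dienamide
Product: 11 (3R,4S,5E,7R)-7-(tert-butyldimethylsilyloxy)-N,N,4,6,10-pentamethyl-9-oxo-3-(triethylsilyloxy)undeca-5,10-dienamide
Conditions: t-BuMe2SiOTf, 2,6-lutidine, CH2Cl2, −78 °C
Reagents that add atoms: tert-butyldimethylsilyl triflate, CC(C)(C)[Si](C)(C)OS(=O)(=O)C(F)(F)F
Why: Silylation of the β-hydroxy ketone with a silyl triflate and a hindered base is fast at low temperature and avoids β-elimination.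

Step 6
Reactants: 11 (3R,4S,5E,7R)-7-(tert-butyldimethylsilyloxy)-N,N,4,6,10-pentamethyl-9-oxo-3-(triethylsilyloxy)undeca-5,10-dienamide
Product: 14 6-[(1R)-1-(tert-butyldimethylsilyloxy)-4-methyl-3-oxopent-4-en-1-yl]-3,6-dimethyl-2-(triethylsilyloxy)bicyclo[2.1.1]hexan-5-one (6-Me syn to the two-carbon bridge, side chain anti; 2-OSiEt3 and 3-Me cis, on the side of the carbonyl bridge), via keteniminium triflate 12 (not isolated), via cyclobutaniminium triflate 13 (not isolated)
Conditions: Tf2O, 2,4,6-collidine, ClCH2CH2Cl (0.01 M), 0 → 83 °C; then aq. NaHCO3, 25 °C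
Reagents that add atoms: water, O
Why: Intramolecular keteniminium–alkene [2+2] cycloaddition in which the iminium carbon (C5) bonds to C10 with tertiary cationic character at C11 that closes onto C6 (the two-atom tether C7–C9 enforces the crossed mode and hence the bicyclo[2.1.1]hexane), the E geometry placing the C11 methyl syn to the C7–C9 bridge and the chain anti, and the C9 methyl and C7 silyloxy group taking the side of C5 away from that methyl, which sets the absolute sense of the cage; hydrolysis gives the cyclobutanone.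

Step 7
Reactants: 14 the bicyclo[2.1.1]hexan-5-one of step 6
Product: 16 tricyclic aldol: C4(Me2)–C5 bond closed, C5–OH (bridgehead, on the face of the C7–C9 bridge), C3 ketone, C1–OTBS, C7–OSiEt3, via copper enolate 15 (not isolated)
Conditions: [(Ph3P)CuH]6 (0.4 equiv), toluene/THF, −40 → −10 °C; aq. NH4Cl
Reagents that add atoms: none
Why: Copper hydride reductive aldol cyclisation: conjugate hydride delivery to the isopropenyl ketone gives the C4 enolate regiospecifically, which adds to the strained C5 cyclobutanone held next to it by the anti chain on C11; C5 becomes a bridgehead, so its configuration is dictated by the ring.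

Step 8
Reactants: 16 tricyclic aldol
Product: 17 diol: as 16 but C3 (R)-CH–OH, oxygen on the C10 side, trans to the C1 oxygen
Conditions: (S)-2-methyl-CBS-oxazaborolidine (0.3 equiv), BH3·SMe2, THF, −20 °C; MeOH
Reagents that add atoms: none
Why: Corey–Bakshi–Shibata reduction, the catalyst differentiating the quaternary C4 (large) from the C2 methylene (small) so that the S catalyst should deliver the 3R alcohol under reagent control.

Step 9
Reactants: 17 diol
Product: 18 C3 4-methoxybenzyl ether of 17 (C5–OH free)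
Conditions: NaH, 4-MeOC6H4CH2Cl, Bu4NI (cat.), DMF, 0 → 25 °C
Reagents that add atoms: 4-methoxybenzyl chloride, COc1ccc(CCl)cc1
Why: Williamson etherification, the secondary alkoxide being alkylated much faster than the tertiary bridgehead alkoxide.

Step 10
Reactants: 18 C3 PMB ether
Product: 19 C5 methyl oxalate of 18
Conditions: MeO2CCOCl, pyridine, DMAP, CH2Cl2, 0 → 25 °C
Reagents that add atoms: methyl chlorooxoacetate, COC(=O)C(Cl)=O
Why: Acylation of the tertiary alcohol with the very reactive oxalyl half-ester chloride gives the radical precursor used for tertiary alcohol deoxygenation.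

Step 11
Reactants: 19 C5 methyl oxalate
Product: 20 deoxygenated tricycle: C5–H, C3–OPMB, C1–OTBS, C7–OSiEt3
Conditions: Bu3SnH, AIBN (cat.), toluene, 110 °C
Reagents that add atoms: none
Why: Barton-type radical deoxygenation of a tertiary oxalate (stannyl radical addition, β-scission to the C5 radical, hydrogen transfer from the stannane); C5 is a bridgehead, so hydrogen can only arrive on the face of the C7–C9 bridge.

Step 12
Reactants: 20 deoxygenated tricycle
Product: 21 C7 alcohol (triethylsilyl group removed)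
Conditions: PPTS (cat.), MeOH/CH2Cl2, 0 °C
Reagents that add atoms: none
Why: Acid-catalysed methanolysis removes the secondary triethylsilyl ether far faster than the hindered TBS ether and leaves the PMB ether.

Step 13
Reactants: 21 C7 alcohol
Product: 22 C7 ketone (a 3-methylbicyclo[2.1.1]hexan-2-one unit)
Conditions: Dess–Martin periodinane, NaHCO3, CH2Cl2, 25 °C
Reagents that add atoms: none
Why: Dess–Martin oxidation of a secondary alcohol under buffered, non-epimerising conditions.

Step 14
Reactants: 22 C7 ketone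
Product: 24 trimethylsilyl enol ether C7(OSiMe3)=C9(Me), via lithium enolate 23 (not isolated)
Conditions: LiN(i-Pr)2, THF, −78 °C; Me3SiCl, Et3N, −78 → 0 °C
Reagents that add atoms: chlorotrimethylsilane, C[Si](C)(C)Cl
Why: Enolate formation and O-silylation; C6 is a cyclobutane bridgehead and cannot enolise, so only the C7=C9 enol ether can form.

Step 15
Reactants: 24 trimethylsilyl enol ether
Product: 26 bromo enone: C7(=O)–C8(Br)=C9(Me) in the bicyclo[3.1.1]hept-3-en-2-one ring, C3–OPMB, C1–OTBS, via dibromocyclopropane 25 (not isolated)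
Conditions: CHBr3, KOt-Bu, pentane, −20 → 25 °C; then toluene, 60 °C
Reagents that add atoms: bromoform, BrC(Br)Br
Why: Dibromocarbene from bromoform and KOt-Bu adds to the only electron-rich alkene, the tetrasubstituted enol ether C7=C9, from the face of C5–H away from the C11 methyl, giving the 1-siloxy-2,2-dibromocyclopropane 25. This cyclopropane opens by a strain- and oxygen-assisted disrotatory two-electron electrocyclic process with loss of the bromide syn to C6/C10, which cleaves the C7–C9 bond and places the carbene carbon C8 between them; bromide then removes the silyl group from the 2-siloxyallyl cation to give the enone. The closest known reaction type is the halocarbene ring expansion of cyclic trimethylsilyl enol ethers to 2-halocycloalk-2-enones. The only ring closed is the transient cyclopropane, by cheletropic [2+1] addition; the six-membered ring arises by opening of its shared C7–C9 bond, not by an end-to-end closure. No new stereocentre remains (C9 becomes sp2; C5, C6, C10 and C11 are untouched). The step needs regiocontrol of the insertion, secured by the non-enolisable bridgehead C6 and the methyl on C9, and the cation is held as an oxocarbenium at C7, which should suppress a cyclobutylcarbinyl shift at C9.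

Step 16
Reactants: 26 bromo enone
Product: 27 enone: C7(=O)–C8H=C9(Me), C3–OPMB, C1–OTBS
Conditions: Pd(OAc)2 (5 mol %), PPh3, HCO2H, Et3N, DMF, 60 °C
Reagents that add atoms: none
Why: Palladium-catalysed formate hydrogenolysis of the vinyl bromide (oxidative addition, hydride from formate, reductive elimination); the β,β-disubstituted enone should resist conjugate reduction.

Step 17
Reactants: 27 enone
Product: 28 C3 alcohol (PMB removed), C1–OTBS
Conditions: DDQ, CH2Cl2/pH 7 buffer, 0 → 25 °C
Reagents that add atoms: none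
Why: Oxidative cleavage of the 4-methoxybenzyl ether by DDQ, which leaves the silyl ether and the enone untouched.

Step 18
Reactants: 28 C3 alcohol; 29 3-methylbut-2-enoyl chloride
Product: 30 C3 3-methylbut-2-enoate (senecioate), C1–OTBS
Conditions: 29, pyridine, DMAP (cat.), CH2Cl2, 0 → 25 °C
Reagents that add atoms: none
Why: DMAP-catalysed acylation of the hindered secondary alcohol; pyridine as the only base limits deconjugation of the acyl group through a vinylketene.

Step 19
Reactants: 30 C3 senecioate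
Product: 31 C1 alcohol, C3 senecioate
Conditions: HF·pyridine, pyridine, THF, 0 → 25 °C
Reagents that add atoms: none
Why: Buffered fluoride desilylation of the hindered TBS ether; the trans 1,3-relation of the two oxygens should prevent acyl migration.

Step 20
Reactants: 31 C1 alcohol; 32 angelic acid
Product: 34 CNP0277258.2 (target), via mixed anhydride 33 (not isolated)
Conditions: 32, 2,4,6-Cl3C6H2COCl, Et3N, toluene, 25 °C; then 31, 80 °C
Reagents that add atoms: none
Why: Yamaguchi-type esterification through the 2,4,6-trichlorobenzoyl mixed anhydride without DMAP, the non-isomerising way to angelates, so the Z geometry should be kept.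

**Compound list**

1 | 3-hydroxy-N,N-dimethylpropanamide | CN(C)C(=O)CCO | starting material
2 | but-3-en-2-yl acetate (racemic) | CC(OC(C)=O)C=C | starting material
3 | N,N-dimethyl-3-oxopropanamide | CN(C)C(=O)CC=O | intermediate
4 | (3R,4S)-3-hydroxy-N,N,4-trimethylhex-5-enamide | CN(C)C(=O)C[C@@H](O)[C@@H](C)C=C | intermediate
5 | (3R,4S)-N,N,4-trimethyl-3-(triethylsilyloxy)hex-5-enamide | CN(C)C(=O)C[C@@H](O[Si](CC)(CC)CC)[C@@H](C)C=C | intermediate
6 | methacrolein | CC(=C)C=O | starting material
7 | (3R,4S,5E)-N,N,4,6-tetramethyl-7-oxo-3-(triethylsilyloxy)hept-5-enamide | CN(C)C(=O)C[C@@H](O[Si](CC)(CC)CC)[C@@H](C)/C=C(\C)C=O | intermediate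
8 | 3-methylbut-3-en-2-one | CC(=O)C(C)=C | starting material
9 | (3-methylbuta-1,3-dien-2-yl)oxy-diisopinocampheylborane (from (−)-Ipc2BCl) | C=C(OB([C@@H]1C[C@@H]2C[C@H]([C@H]1C)C2(C)C)[C@@H]1C[C@@H]2C[C@H]([C@H]1C)C2(C)C)C(C)=C | intermediate
10 | (3R,4S,5E,7R)-7-hydroxy-N,N,4,6,10-pentamethyl-9-oxo-3-(triethylsilyloxy)undeca-5,10-dienamide | CN(C)C(=O)C[C@@H](O[Si](CC)(CC)CC)[C@@H](C)/C=C(\C)[C@H](O)CC(=O)C(C)=C | intermediate
11 | (3R,4S,5E,7R)-7-(tert-butyldimethylsilyloxy)-N,N,4,6,10-pentamethyl-9-oxo-3-(triethylsilyloxy)undeca-5,10-dienamide | CN(C)C(=O)C[C@@H](O[Si](CC)(CC)CC)[C@@H](C)/C=C(\C)[C@H](O[Si](C)(C)C(C)(C)C)CC(=O)C(C)=C | intermediate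
12 | keteniminium triflate of 11 (Me2N+=C5=C6H) | C[N+](C)=C=C[C@@H](O[Si](CC)(CC)CC)[C@@H](C)/C=C(\C)[C@H](O[Si](C)(C)C(C)(C)C)CC(=O)C(C)=C.[O-]S(=O)(=O)C(F)(F)F | intermediate
13 | cyclobutaniminium triflate (C5=N+Me2 analogue of 14) | C[N+](C)=C1[C@H]2[C@@H](O[Si](CC)(CC)CC)[C@@H](C)[C@@H]1[C@@]2(C)[C@H](O[Si](C)(C)C(C)(C)C)CC(=O)C(C)=C.[O-]S(=O)(=O)C(F)(F)F | intermediate
14 | 6-[(1R)-1-(tert-butyldimethylsilyloxy)-4-methyl-3-oxopent-4-en-1-yl]-3,6-dimethyl-2-(triethylsilyloxy)bicyclo[2.1.1]hexan-5-one (6-Me syn to the two-carbon bridge; 2-OSiEt3 and 3-Me cis, on the carbonyl side) | O=C1[C@H]2[C@@H](O[Si](CC)(CC)CC)[C@@H](C)[C@@H]1[C@@]2(C)[C@H](O[Si](C)(C)C(C)(C)C)CC(=O)C(C)=C | intermediate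
15 | C4 enolate of 14 with monovalent copper (Ph3P-ligated) | O=C1[C@H]2[C@@H](O[Si](CC)(CC)CC)[C@@H](C)[C@@H]1[C@@]2(C)[C@H](O[Si](C)(C)C(C)(C)C)CC(O[Cu])=C(C)C | intermediate
16 | tricyclic aldol: C5–OH, C3 ketone, C1–OTBS (O toward C6), C7–OSiEt3 and C9–Me toward C5 | CC(C)(C)[Si](C)(C)O[C@@H]1CC(=O)C(C)(C)[C@]2(O)[C@H]3[C@@H](O[Si](CC)(CC)CC)[C@@H](C)[C@@H]2[C@]31C | intermediate
17 | diol: as 16 with C3 (R)-OH (O toward C10) | CC(C)(C)[Si](C)(C)O[C@@H]1C[C@@H](O)C(C)(C)[C@]2(O)[C@H]3[C@@H](O[Si](CC)(CC)CC)[C@@H](C)[C@@H]2[C@]31C | intermediate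
18 | C3 4-methoxybenzyl ether of 17 | CC(C)(C)[Si](C)(C)O[C@@H]1C[C@@H](OCc4ccc(OC)cc4)C(C)(C)[C@]2(O)[C@H]3[C@@H](O[Si](CC)(CC)CC)[C@@H](C)[C@@H]2[C@]31C | intermediate
19 | C5 methyl oxalate of 18 | CC(C)(C)[Si](C)(C)O[C@@H]1C[C@@H](OCc4ccc(OC)cc4)C(C)(C)[C@]2(OC(=O)C(=O)OC)[C@H]3[C@@H](O[Si](CC)(CC)CC)[C@@H](C)[C@@H]2[C@]31C | intermediate
20 | deoxygenated tricycle (C5–H) | CC(C)(C)[Si](C)(C)O[C@@H]1C[C@@H](OCc4ccc(OC)cc4)C(C)(C)[C@@H]2[C@H]3[C@@H](O[Si](CC)(CC)CC)[C@@H](C)[C@@H]2[C@]31C | intermediate
21 | C7 alcohol | CC(C)(C)[Si](C)(C)O[C@@H]1C[C@@H](OCc4ccc(OC)cc4)C(C)(C)[C@@H]2[C@H]3[C@@H](O)[C@@H](C)[C@@H]2[C@]31C | intermediate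
22 | C7 ketone (bicyclo[2.1.1]hexan-2-one unit) | CC(C)(C)[Si](C)(C)O[C@@H]1C[C@@H](OCc4ccc(OC)cc4)C(C)(C)[C@@H]2[C@H]3C(=O)[C@@H](C)[C@@H]2[C@]31C | intermediate
23 | lithium enolate of 22 (C7=C9) | CC(C)(C)[Si](C)(C)O[C@@H]1C[C@@H](OCc4ccc(OC)cc4)C(C)(C)[C@@H]2[C@H]3C(O[Li])=C(C)[C@@H]2[C@]31C | intermediate
24 | trimethylsilyl enol ether C7(OSiMe3)=C9(Me) | CC(C)(C)[Si](C)(C)O[C@@H]1C[C@@H](OCc4ccc(OC)cc4)C(C)(C)[C@@H]2[C@H]3C(O[Si](C)(C)C)=C(C)[C@@H]2[C@]31C | intermediate
25 | dibromocyclopropane (C8Br2 across C7/C9, on the C5 side) | CC(C)(C)[Si](C)(C)O[C@@H]1C[C@@H](OCc5ccc(OC)cc5)C(C)(C)[C@@H]2[C@H]3[C@@]4(O[Si](C)(C)C)C(Br)(Br)[C@@]4(C)[C@@H]2[C@]31C | intermediate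
26 | bromo enone (C8–Br) | CC(C)(C)[Si](C)(C)O[C@@H]1C[C@@H](OCc4ccc(OC)cc4)C(C)(C)[C@@H]2[C@H]3C(=O)C(Br)=C(C)[C@@H]2[C@]31C | intermediate
27 | enone, C3–OPMB, C1–OTBS | CC(C)(C)[Si](C)(C)O[C@@H]1C[C@@H](OCc4ccc(OC)cc4)C(C)(C)[C@@H]2[C@H]3C(=O)C=C(C)[C@@H]2[C@]31C | intermediate
28 | enone, C3–OH, C1–OTBS | CC(C)(C)[Si](C)(C)O[C@@H]1C[C@@H](O)C(C)(C)[C@@H]2[C@H]3C(=O)C=C(C)[C@@H]2[C@]31C | intermediate
29 | 3-methylbut-2-enoyl chloride | CC(C)=CC(Cl)=O | starting material
30 | enone, C3 senecioate, C1–OTBS | CC(C)(C)[Si](C)(C)O[C@@H]1C[C@@H](OC(=O)C=C(C)C)C(C)(C)[C@@H]2[C@H]3C(=O)C=C(C)[C@@H]2[C@]31C | intermediate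
31 | enone, C3 senecioate, C1–OH | O[C@@H]1C[C@@H](OC(=O)C=C(C)C)C(C)(C)[C@@H]2[C@H]3C(=O)C=C(C)[C@@H]2[C@]31C | intermediate
32 | angelic acid | C/C=C(/C)C(=O)O | starting material
33 | angelic 2,4,6-trichlorobenzoic anhydride | C/C=C(/C)C(=O)OC(=O)c1c(Cl)cc(Cl)cc1Cl | intermediate
34 | CNP0277258.2 | C/C=C(/C)C(=O)O[C@@H]1C[C@@H](OC(=O)C=C(C)C)C(C)(C)[C@@H]2[C@H]3C(=O)C=C(C)[C@@H]2[C@]31C | target

**Summary**

Total step count: 20. Longest linear sequence: 20 steps (from 1).

The three steps most likely to fail: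

Step 6. The cation formed after the first C–C bond may live long enough to rotate about C10–C11 and scramble the C11 configuration, and triflic acid may strip the silyl ethers or the C7 silyloxy group may be eliminated. The fallback sets out from 11 and returns at 14 through a concerted, acid-free ketene cycloaddition, at the cost of the lower efficiency expected for an aldoketene under high dilution. O-Methylation of the amide (MeOTf, 2,6-di-tert-butyl-4-methylpyridine, CH2Cl2) and hydrolysis of the imidate salt with aqueous NaHCO3 give methyl ester F1. Me3SnOH (ClCH2CH2Cl, 80 °C) gives acid F2. 1-Chloro-N,N,2-trimethylprop-1-en-1-amine gives acid chloride F3, which is added slowly to Et3N in toluene at 110 °C; ketene F4 closes by the thermal [2+2] to 14.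

Step 7. The copper enolate may be protonated or may shift to C2 by proton transfer before it reaches the hindered ketone, and the aldolate may revert. The fallback sets out from 14 and returns at 16. Conjugate hydrosilylation ((Ph3P)3RhCl cat., Et3SiH, benzene, 50 °C) gives the regiodefined triethylsilyl enol ether F5. NBS (THF, −78 °C) gives the tertiary α-bromo ketone F6. SmI2 (THF, −78 °C) then closes the ring by a Reformatsky-type addition whose samarium aldolate does not revert, giving 16.

Step 15. The carbene may fail to add to the hindered tetrasubstituted enol ether, the base may cleave the silyl enol ether first, or the cationic opening may trigger a skeletal shift of the cyclobutane. The fallback sets out from 24 and returns at 27 (Ito–Saegusa ring expansion). Et2Zn/CH2I2 (CH2Cl2, 0 °C) gives siloxycyclopropane F7. FeCl3 (DMF, 0 °C) opens the C7–C9 bond oxidatively to the β-chloro ketone F8 (C9 epimers). NaOAc (MeOH, 65 °C) eliminates HCl to the enone 27. In this fallback fast chlorine transfer has to outrun opening of the cyclobutane by the C9 radical.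

Further compounds

F1 | step 6 | methyl ester corresponding to amide 11 | COC(=O)C[C@@H](O[Si](CC)(CC)CC)[C@@H](C)/C=C(\C)[C@H](O[Si](C)(C)C(C)(C)C)CC(=O)C(C)=C
F2 | step 6 | carboxylic acid corresponding to 11 | OC(=O)C[C@@H](O[Si](CC)(CC)CC)[C@@H](C)/C=C(\C)[C@H](O[Si](C)(C)C(C)(C)C)CC(=O)C(C)=C
F3 | step 6 | acid chloride of F2 | ClC(=O)C[C@@H](O[Si](CC)(CC)CC)[C@@H](C)/C=C(\C)[C@H](O[Si](C)(C)C(C)(C)C)CC(=O)C(C)=C
F4 | step 6 | ketene from F3 (O=C5=C6H) | O=C=C[C@@H](O[Si](CC)(CC)CC)[C@@H](C)/C=C(\C)[C@H](O[Si](C)(C)C(C)(C)C)CC(=O)C(C)=C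
F5 | step 7 | triethylsilyl enol ether C3(OSiEt3)=C4Me2 of the reduced side chain of 14 | O=C1[C@H]2[C@@H](O[Si](CC)(CC)CC)[C@@H](C)[C@@H]1[C@@]2(C)[C@H](O[Si](C)(C)C(C)(C)C)CC(O[Si](CC)(CC)CC)=C(C)C
F6 | step 7 | tertiary α-bromo ketone (C4–Br) | O=C1[C@H]2[C@@H](O[Si](CC)(CC)CC)[C@@H](C)[C@@H]1[C@@]2(C)[C@H](O[Si](C)(C)C(C)(C)C)CC(=O)C(C)(C)Br
F7 | step 15 | siloxycyclopropane (CH2 across C7/C9) | CC(C)(C)[Si](C)(C)O[C@@H]1C[C@@H](OCc5ccc(OC)cc5)C(C)(C)[C@@H]2[C@H]3[C@@]4(O[Si](C)(C)C)C[C@@]4(C)[C@@H]2[C@]31C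
F8 | step 15 | ring-expanded β-chloro ketone (C9–Cl, epimers) | CC(C)(C)[Si](C)(C)O[C@@H]1C[C@@H](OCc4ccc(OC)cc4)C(C)(C)[C@@H]2[C@H]3C(=O)CC(C)(Cl)[C@@H]2[C@]31C
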